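The constants are invented; the flask was simulated.

The ratio that opens this flask is that of two rates competing for the same initiator, so time drops out of it: at the start, impurity takes initiator 28.0 times as fast as free monomer does. Pre-initiator turns into initiator with a half-life of 0.68 min, far shorter than the run. Initiator then either begins a chain on free monomer or is spent on impurity, and each living end goes on adding free monomer.

- Monday's: free monomer 2.8 M; pre-initiator 56 mM; impurity 9.4 mM; time 40 min
- Sunday's: free monomer 2.8 M; pre-initiator 20 mM; impurity 9.4 mM; time 40 min

    free monomer + initiator → living end + monomer in chains (k1 = 0.024 /M/s)
    free monomer + living end → monomer in chains + living end, rate k2*[living end]*[free monomer] (k2 = 0.039 /M/s)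
    initiator + impurity → spent initiator (k3 = 200 /M/s)
    pre-initiator → initiator (k4 = 0.017 /s)

1. which of the two ends with the longer chains by the average number of monomer units in a chain (chains begun, living or dead) ("neither" if they lie within 10 %) (Monday's / Sunday's / neither)
2. average number of monomer units in a chain (chains begun, living or dead) at the end, Monday's
3. average number of monomer units in a chain (chains begun, living or dead) at the end, Sunday's

Because impurity is so much faster, this reckoning lets it cost initiator one for one. The chains begun, as a fraction of the free monomer charged, then form the chain share, pre-initiator charge less impurity charge over free monomer charge: 1.66 % for Monday's and 0.379 % for Sunday's. Average length is the fraction of free monomer converted divided by the chain share, so its ceiling is the inverse of that share.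

The charges act through this share. More pre-initiator raises the share, which lowers the ceiling but speeds conversion, since free monomer decays pseudo-first-order with the living ends constant. Impurity lowers the share, taking 16.8 % of Monday's pre-initiator charge and 47.0 % of Sunday's. More free monomer, at fixed pre-initiator and impurity, lowers the share and raises the ceiling. Time acts through conversion: by this reckoning, Monday's converts 98.7 % and Sunday's 62.9 %. The lengths are 59.3 for Monday's and 166 for Sunday's, so the longer chains belong to Sunday's.

The forecast gives Sunday's, with 59 (56 to 62) for Monday's and 162 (150 to 175) for Sunday's, on the ground that “The impurity destroys initiator almost stoichiometrically because it is so fast”. Its Sunday's figure lies below this reckoning's.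

The simulation gives 59.2 for Monday's and 162 for Sunday's, so Sunday's ends with the longer chains.

At 400 min, Monday's reads 60.1 and Sunday's 264, against ceilings of 60.2 and 264. The neighbouring flask, Monday's with 0.014 M of pre-initiator, has a chain share of 0.164 %. The same reckoning leaves 65.0 % of its free monomer and gives a length of 213. That flask ends with living end at 0.00460 M, a length of 204 and 66.4 % of its free monomer remaining.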